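Retrosynthesis first takes the two side-chain carbinol C-H bonds back to a 1,2-diketone. It then cuts C1'-C2' (acetyl anion plus C5 aldehyde), then C3a-C7a, C6-C7 and C7-O together (furan-yne cycloisomerisation), then O1-C7a (O-ethynylation) and C3-C3a (ketone α-heteroarylation).
The enabling feature is ring A (C3a, C4, C5, C6, C7, C7a): it carries O1 on C7a and a second oxygen on the adjacent C7, next to the C3a/C7a fusion with ring B. An ynol ether (C7a, C7) tied through O1-C2-C3 to C2 of a furan (C3a, C4, C5, C6) gives exactly this array, and the furan oxygen ends up on C7.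
In the forward direction the open chain aryl-C2-C3-furyl is joined first, rings B and A then close together in one operation, and the C5 side chain is grown last.
C2 and C3 are set on the open chain by one asymmetric hydrogenation with dynamic kinetic resolution and are spectators afterwards.
C1' and C2' are set by one catalyst-controlled double transfer hydrogenation of the diketone, which gives the anti (erythro) diol.

Key step: step 7

Assumption: benzofuran numbering (O1, C2, C3, C3a, C4 to C7, C7a; side chain C1' to C3') is used for all intermediates, and both ruthenium catalysts are taken to induce in the sense known for simple aryl ketones.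

Step 1
Reactants: 1 methyl furan-3-carboxylate
Product: 2 methyl 5-bromofuran-3-carboxylate
Conditions: Br2 (1.05 equiv), AcOH, 40 °C
Reagents that add atoms: bromine, BrBr
Why: Electrophilic aromatic bromination of a 3-acylfuran goes to C5, the α-position whose σ-complex places no positive charge on the ester-bearing carbon.

Step 2
Reactants: 2 methyl 5-bromofuran-3-carboxylate
Product: 3 (5-bromofuran-3-yl)methanol
Conditions: i-Bu2AlH (2.2 equiv), CH2Cl2, -78 °C to 0 °C; aq potassium sodium tartrate
Reagents that add atoms: none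
Why: Aluminium hydride reduction of the ester at low temperature gives the primary alcohol and leaves the C-Br bond and the furan untouched.

Step 3
Reactants: 3 (5-bromofuran-3-yl)methanol
Product: 4 tert-butyl[(5-bromofuran-3-yl)methoxy]dimethylsilane
Conditions: TBSCl, imidazole, CH2Cl2, 0 °C to rt
Reagents that add atoms: tert-butyldimethylsilyl chloride (TBSCl), CC(C)(C)[Si](C)(C)Cl
Why: Imidazole-promoted silylation masks the primary alcohol as a TBS ether that tolerates the alkoxide, KH and n-BuLi used later.

Step 4
Reactants: 4 tert-butyl[(5-bromofuran-3-yl)methoxy]dimethylsilane; 5 1-(3,4-dimethoxyphenyl)propan-1-one (3',4'-dimethoxypropiophenone)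
Product: 6 rac-2-[4-(tert-butyldimethylsilyloxymethyl)furan-2-yl]-1-(3,4-dimethoxyphenyl)propan-1-one
Conditions: Pd2(dba)3 (1 mol %), XPhos (4 mol %), NaOtBu (1.5 equiv), toluene, 70 °C
Reagents that add atoms: none
Why: In this palladium-catalysed ketone α-arylation (Buchwald-Hartwig type) zerovalent palladium inserts into the furyl C-Br bond, the sodium enolate of 5 replaces bromide and reductive elimination forms the C3-C3a bond, a second arylation is held back because it would build a quaternary centre, and the new stereocentre is deliberately left racemic.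

Step 5
Reactants: 6 rac-2-[4-(tert-butyldimethylsilyloxymethyl)furan-2-yl]-1-(3,4-dimethoxyphenyl)propan-1-one
Product: 7 (1S,2R)-2-[4-(tert-butyldimethylsilyloxymethyl)furan-2-yl]-1-(3,4-dimethoxyphenyl)propan-1-ol
Conditions: trans-RuCl2[(R)-xylbinap][(R)-daipen] (0.5 mol %), KOtBu (15 mol %), H2 (10 atm), i-PrOH, 25 °C
Reagents that add atoms: none
Why: In this Noyori asymmetric hydrogenation with dynamic kinetic resolution KOtBu keeps the α-centre of 6 (flanked by aroyl and furyl) racemising, the (R)/(R) catalyst sets the carbinol centre (future C2) as S as it does for simple aryl ketones, and only the (S)-ketone offers that face as its Felkin-Anh face, so the methyl-bearing centre (future C3) is funnelled into the (1S,2R) isomer that maps onto the trans ring.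

Step 6
Reactants: 7 (1S,2R)-2-[4-(tert-butyldimethylsilyloxymethyl)furan-2-yl]-1-(3,4-dimethoxyphenyl)propan-1-ol; 8 trichloroethylene
Product: 11 (1S,2R)-2-[4-(tert-butyldimethylsilyloxymethyl)furan-2-yl]-1-(3,4-dimethoxyphenyl)-1-(ethynyloxy)propane, via dichlorovinyl ether 9 (not isolated), via lithium alkoxyacetylide 10 (not isolated)
Conditions: KH, THF, 0 °C; 8, -50 °C to rt; n-BuLi (2.5 equiv), -78 °C to -40 °C; H2O, -78 °C; cold work-up, Et3N-washed silica, used at once
Reagents that add atoms: none
Why: In the trichloroethylene route to ynol ethers the potassium alkoxide adds to dichloroacetylene released in situ to give 9, n-BuLi eliminates HCl and exchanges the remaining chlorine for lithium to give 10, and water protonates it, no bond to either stereocentre being touched and secondary benzylic alcohols being established substrates.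

Step 7
Reactants: 11 (1S,2R)-2-[4-(tert-butyldimethylsilyloxymethyl)furan-2-yl]-1-(3,4-dimethoxyphenyl)-1-(ethynyloxy)propane
Product: 14 (2S,3S)-5-(tert-butyldimethylsilyloxymethyl)-2-(3,4-dimethoxyphenyl)-3-methyl-2,3-dihydro-1-benzofuran-7-ol, via oxepine 12 (not isolated), via arene oxide 13 (not isolated)
Conditions: Ph3PAuNTf2 (3 mol %), 4 Å molecular sieves, CH2Cl2, 0 °C to 20 °C
Reagents that add atoms: none
Why: Monovalent gold coordinates the alkyne of 11 and, with the push of O1, polarises it toward a ketene-oxonium form whose electrophilic site is the oxygen-bearing carbon (future C7a), so furan C2 (future C3a) attacks there in a 5-exo-dig closure of ring B. The gold-bound cyclopropyl carbene reached in this way breaks the old furan C2-O bond and unfolds to a dienal carbene, whose aldehyde oxygen adds to the carbene carbon (C7-O bond) and releases the catalyst from oxepine 12. Ring A closes by disrotatory 6π electrocyclisation of 12, which makes the C6-C7 bond and gives arene oxide 13, and 13 aromatises to phenol 14. The closest known reaction is the Hashmi phenol synthesis in its alkynyl ether variant, which is established for 2-(furan-2-yl)ethyl ynol ethers and gives 2,3-dihydrobenzofuran-7-ols. No lasting stereocentre is created: C2 and C3 sit on the saturated tether outside the reacting π system and are carried through unchanged, and the two epoxide carbons of 13 become planar on aromatisation. The selectivity needed is opening of 13 at C6-O instead of C7-O, which O1 on C7a secures because only the cation left by C6-O cleavage is conjugated with it, while chemoselectivity against retro-ene loss of ketene, [3,3] shift and hydration rests on the low temperature, the short reaction time and the sieves.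

Step 8
Reactants: 14 (2S,3S)-5-(tert-butyldimethylsilyloxymethyl)-2-(3,4-dimethoxyphenyl)-3-methyl-2,3-dihydro-1-benzofuran-7-ol
Product: 15 tert-butyl{[(2S,3S)-2-(3,4-dimethoxyphenyl)-7-methoxy-3-methyl-2,3-dihydro-1-benzofuran-5-yl]methoxy}dimethylsilane
Conditions: MeI, K2CO3, acetone, rt
Reagents that add atoms: iodomethane (MeI), CI
Why: Williamson methylation of the only acidic OH installs the C7 methyl ether under conditions that affect neither the silyl ether nor the benzylic stereocentres.

Step 9
Reactants: 15 tert-butyl{[(2S,3S)-2-(3,4-dimethoxyphenyl)-7-methoxy-3-methyl-2,3-dihydro-1-benzofuran-5-yl]methoxy}dimethylsilane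
Product: 16 [(2S,3S)-2-(3,4-dimethoxyphenyl)-7-methoxy-3-methyl-2,3-dihydro-1-benzofuran-5-yl]methanol
Conditions: Bu4NF, THF, 0 °C to rt
Reagents that add atoms: none
Why: Fluoride-driven Si-O cleavage frees the primary benzylic alcohol without acid, so the ionisable C2-O1 bond is not at risk.

Step 10
Reactants: 16 [(2S,3S)-2-(3,4-dimethoxyphenyl)-7-methoxy-3-methyl-2,3-dihydro-1-benzofuran-5-yl]methanol
Product: 17 (2S,3S)-2-(3,4-dimethoxyphenyl)-7-methoxy-3-methyl-2,3-dihydro-1-benzofuran-5-carbaldehyde
Conditions: MnO2 (excess), CH2Cl2, rt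
Reagents that add atoms: none
Why: MnO2 oxidation is selective for the electron-rich benzylic alcohol and stops at the aldehyde without dehydrogenating ring B.

Step 11
Reactants: 17 (2S,3S)-2-(3,4-dimethoxyphenyl)-7-methoxy-3-methyl-2,3-dihydro-1-benzofuran-5-carbaldehyde; 18 ethyl vinyl ether
Product: 20 1-[(2S,3S)-2-(3,4-dimethoxyphenyl)-7-methoxy-3-methyl-2,3-dihydro-1-benzofuran-5-yl]-1-hydroxypropan-2-one (both C1' epimers), via enol ether adduct 19 (not isolated)
Conditions: 18, t-BuLi, THF, -78 °C to 0 °C; 17, -78 °C; 0.5 M aq HCl, THF, 0 °C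
Reagents that add atoms: water, O
Why: α-Lithiated ethyl vinyl ether acts as an acetyl anion equivalent that adds 1,2 to the aldehyde and forms the C1'-C2' bond, dilute acid hydrolyses the enol ether of 19 far faster than it ionises the benzylic alcohol, and the new carbinol centre is formed unselectively because step 12 erases it.

Step 12
Reactants: 20 1-[(2S,3S)-2-(3,4-dimethoxyphenyl)-7-methoxy-3-methyl-2,3-dihydro-1-benzofuran-5-yl]-1-hydroxypropan-2-one
Product: 21 1-[(2S,3S)-2-(3,4-dimethoxyphenyl)-7-methoxy-3-methyl-2,3-dihydro-1-benzofuran-5-yl]propane-1,2-dione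
Conditions: Dess-Martin periodinane, CH2Cl2, 0 °C to rt
Reagents that add atoms: none
Why: Dess-Martin oxidation converts the acyloin into the 1,2-diketone under near-neutral conditions and removes the undefined carbinol centre.

Step 13
Reactants: 21 1-[(2S,3S)-2-(3,4-dimethoxyphenyl)-7-methoxy-3-methyl-2,3-dihydro-1-benzofuran-5-yl]propane-1,2-dione
Product: 23 (1S,2R)-1-[(2S,3S)-2-(3,4-dimethoxyphenyl)-7-methoxy-3-methyl-2,3-dihydro-1-benzofuran-5-yl]propane-1,2-diol (CNP0249073.4), via hydroxy ketone 22 (not isolated)
Conditions: RuCl[(R,R)-TsDPEN](p-cymene) (2 mol %), HCO2H/Et3N (5:2), 40 °C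
Reagents that add atoms: none
Why: In this Noyori-Ikariya asymmetric transfer hydrogenation of a 1-arylpropane-1,2-dione the acetyl carbonyl is reduced first to the (R)-hydroxy ketone 22 and the aryl ketone second, each under control of the (R,R) catalyst with the flanking π system taking the place of the aryl group of acetophenone, which gives the anti (1'S,2'R) diol while the distant C2 and C3 centres have no influence.

Compound list
1 | methyl furan-3-carboxylate | COC(=O)c1ccoc1 | starting material
2 | methyl 5-bromofuran-3-carboxylate | COC(=O)c1coc(Br)c1 | intermediate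
3 | (5-bromofuran-3-yl)methanol | OCc1coc(Br)c1 | intermediate
4 | tert-butyl[(5-bromofuran-3-yl)methoxy]dimethylsilane | CC(C)(C)[Si](C)(C)OCc1coc(Br)c1 | intermediate
5 | 1-(3,4-dimethoxyphenyl)propan-1-one | CCC(=O)c1ccc(OC)c(OC)c1 | starting material
6 | rac-2-[4-(tert-butyldimethylsilyloxymethyl)furan-2-yl]-1-(3,4-dimethoxyphenyl)propan-1-one | COc1ccc(C(=O)C(C)c2cc(CO[Si](C)(C)C(C)(C)C)co2)cc1OC | intermediate
7 | (1S,2R)-2-[4-(tert-butyldimethylsilyloxymethyl)furan-2-yl]-1-(3,4-dimethoxyphenyl)propan-1-ol | COc1ccc([C@H]([C@@H](C)c2cc(CO[Si](C)(C)C(C)(C)C)co2)O)cc1OC | intermediate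
8 | trichloroethylene | ClC=C(Cl)Cl | starting material
9 | (E)-1,2-dichlorovinyl ether of 7 (not isolated) | COc1ccc([C@H]([C@@H](C)c2cc(CO[Si](C)(C)C(C)(C)C)co2)O/C(Cl)=C\Cl)cc1OC | intermediate
10 | lithium alkoxyacetylide, the C-lithiated form of 11 (not isolated) | COc1ccc([C@H]([C@@H](C)c2cc(CO[Si](C)(C)C(C)(C)C)co2)OC#C[Li])cc1OC | intermediate
11 | (1S,2R)-2-[4-(tert-butyldimethylsilyloxymethyl)furan-2-yl]-1-(3,4-dimethoxyphenyl)-1-(ethynyloxy)propane (ethynyl ether of 7) | COc1ccc([C@H]([C@@H](C)c2cc(CO[Si](C)(C)C(C)(C)C)co2)OC#C)cc1OC | intermediate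
12 | (2S,3S)-2,3-dihydrofuro[2,3-c]oxepine with oxygen bridging C6 and C7, double bonds C7=C7a, C3a=C4 and C5=C6, substituents as in 14 (not isolated) | COc1ccc([C@H]2OC3=COC=C(CO[Si](C)(C)C(C)(C)C)C=C3[C@@H]2C)cc1OC | intermediate
13 | 6,7-arene oxide of 14, diene C7a=C3a-C4=C5, epoxide face undefined (not isolated) | COc1ccc([C@H]2OC3=C(C=C(CO[Si](C)(C)C(C)(C)C)C4OC34)[C@@H]2C)cc1OC | intermediate
14 | (2S,3S)-5-(tert-butyldimethylsilyloxymethyl)-2-(3,4-dimethoxyphenyl)-3-methyl-2,3-dihydro-1-benzofuran-7-ol | COc1ccc([C@H]2Oc3c(O)cc(CO[Si](C)(C)C(C)(C)C)cc3[C@@H]2C)cc1OC | intermediate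
15 | tert-butyl{[(2S,3S)-2-(3,4-dimethoxyphenyl)-7-methoxy-3-methyl-2,3-dihydro-1-benzofuran-5-yl]methoxy}dimethylsilane | COc1ccc([C@H]2Oc3c(OC)cc(CO[Si](C)(C)C(C)(C)C)cc3[C@@H]2C)cc1OC | intermediate
16 | [(2S,3S)-2-(3,4-dimethoxyphenyl)-7-methoxy-3-methyl-2,3-dihydro-1-benzofuran-5-yl]methanol | COc1ccc([C@H]2Oc3c(OC)cc(CO)cc3[C@@H]2C)cc1OC | intermediate
17 | (2S,3S)-2-(3,4-dimethoxyphenyl)-7-methoxy-3-methyl-2,3-dihydro-1-benzofuran-5-carbaldehyde | COc1ccc([C@H]2Oc3c(OC)cc(C=O)cc3[C@@H]2C)cc1OC | intermediate
18 | ethyl vinyl ether | C=COCC | starting material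
19 | 1-[(2S,3S)-2-(3,4-dimethoxyphenyl)-7-methoxy-3-methyl-2,3-dihydro-1-benzofuran-5-yl]-2-ethoxyprop-2-en-1-ol, both C1' epimers (not isolated) | COc1ccc([C@H]2Oc3c(OC)cc(C(O)C(=C)OCC)cc3[C@@H]2C)cc1OC | intermediate
20 | 1-[(2S,3S)-2-(3,4-dimethoxyphenyl)-7-methoxy-3-methyl-2,3-dihydro-1-benzofuran-5-yl]-1-hydroxypropan-2-one, both C1' epimers | COc1ccc([C@H]2Oc3c(OC)cc(C(O)C(C)=O)cc3[C@@H]2C)cc1OC | intermediate
21 | 1-[(2S,3S)-2-(3,4-dimethoxyphenyl)-7-methoxy-3-methyl-2,3-dihydro-1-benzofuran-5-yl]propane-1,2-dione | COc1ccc([C@H]2Oc3c(OC)cc(C(=O)C(C)=O)cc3[C@@H]2C)cc1OC | intermediate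
22 | (2R)-1-[(2S,3S)-2-(3,4-dimethoxyphenyl)-7-methoxy-3-methyl-2,3-dihydro-1-benzofuran-5-yl]-2-hydroxypropan-1-one (not isolated) | COc1ccc([C@H]2Oc3c(OC)cc(C(=O)[C@@H](C)O)cc3[C@@H]2C)cc1OC | intermediate
23 | (1S,2R)-1-[(2S,3S)-2-(3,4-dimethoxyphenyl)-7-methoxy-3-methyl-2,3-dihydro-1-benzofuran-5-yl]propane-1,2-diol | COc1ccc([C@H]2Oc3c(OC)cc([C@H](O)[C@@H](C)O)cc3[C@@H]2C)cc1OC | target

Total step count: 13. Longest linear sequence: 13 steps (1 to 23); 5, 8 and 18 enter at steps 4, 6 and 11.

Steps most likely to fail

**Risk 1 (step 7).**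
- Once gold is bound, the ynol ether oxygen carries positive charge, and the electron-rich benzylic C2-O1 bond may ionise before the furan attacks.
- Traces of water may hydrate the alkyne.
- The furan, with its unsubstituted C5, may oligomerise.

The fallback builds ring B on a ready-made benzene ring A and uses no gold. It sets out from 5 and comes back at 17.
- Commercial 5-bromovanillin (O=Cc1cc(Br)c(O)c(OC)c1) already shows the oxygen, methoxy, formyl and halogen pattern of ring A.
- Benzylation (BnBr, K2CO3, DMF) should give 4-(benzyloxy)-3-bromo-5-methoxybenzaldehyde F1. Ethylene glycol with TsOH should then give 2-[4-(benzyloxy)-3-bromo-5-methoxyphenyl]-1,3-dioxolane F2.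
- α-Arylation of 5 with F2 under the conditions of step 4 should give the racemic aryl ketone F3.
- The hydrogenation of step 5 should give the (1S,2S)-alcohol F4, and hydrogenolysis (H2, Pd/C, EtOAc) should give the free phenol F5.
- TsOH in wet acetone should then close ring B and unmask the aldehyde in the same operation, arriving at 17. The phenol captures the dimethoxybenzyl cation on the face anti to the C3 methyl group.

**Risk 2 (step 6).**
- O-Vinylation of the hindered potassium alkoxide may be sluggish.
- The base may degrade the substrate.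
- The ethynyl ether may be lost during work-up through hydrolysis, retro-ene fragmentation or [3,3] shift.

The fallback makes the alkyne carbons from a formate by olefination and needs no alkoxide. It sets out from 7 and comes back at 10, which is protonated to 11 as in step 6.
- Acetic formic anhydride and pyridine at 0 °C should give the formate ester F6.
- Dichloro-olefination of the formyl group (PPh3, CCl4, THF, 60 °C; Appel-Ramirez type) should give the 2,2-dichlorovinyl ether F7.
- n-BuLi (2.2 equiv, -78 °C) should eliminate and exchange to 10.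
- The crude solution of 11 would then be dried and taken straight into step 7.

**Risk 3 (step 5).**
- Racemisation of the ketone may lag behind its reduction.
- Catalyst control and Felkin-Anh preference may fail to reinforce each other, which would erode both diastereo- and enantioselection.

The fallback takes the absolute configuration from a C-C coupling and the relative configuration from substrate control. It sets out from 4 and 5 and comes back at 7.
- CuBr2 in refluxing EtOAc/CHCl3 should convert 5 into 2-bromo-1-(3,4-dimethoxyphenyl)propan-1-one F8.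
- Bromine-lithium exchange on 4 (n-BuLi, THF, -78 °C) should give the furyllithium F9, and ZnI2 should give the furylzinc iodide F10.
- Stereoconvergent nickel-catalysed Negishi arylation of the racemic bromoketone (NiCl2(glyme), chiral pybox ligand, glyme/THF, -30 °C) should give the (S)-ketone F11 under base-free conditions that do not racemise it.
- LiBH(s-Bu)3 in THF at -78 °C should reduce it along the Felkin-Anh trajectory to 7.

Further compounds
F1 | step 7 | 4-(benzyloxy)-3-bromo-5-methoxybenzaldehyde | COc1cc(C=O)cc(Br)c1OCc1ccccc1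
F2 | step 7 | 2-[4-(benzyloxy)-3-bromo-5-methoxyphenyl]-1,3-dioxolane | COc1cc(C2OCCO2)cc(Br)c1OCc1ccccc1
F3 | step 7 | rac-2-[2-(benzyloxy)-5-(1,3-dioxolan-2-yl)-3-methoxyphenyl]-1-(3,4-dimethoxyphenyl)propan-1-one | COc1ccc(C(=O)C(C)c2cc(C3OCCO3)cc(OC)c2OCc2ccccc2)cc1OC
F4 | step 7 | (1S,2S)-2-[2-(benzyloxy)-5-(1,3-dioxolan-2-yl)-3-methoxyphenyl]-1-(3,4-dimethoxyphenyl)propan-1-ol | COc1ccc([C@H]([C@@H](C)c2cc(C3OCCO3)cc(OC)c2OCc2ccccc2)O)cc1OC
F5 | step 7 | 2-[(1S,2S)-1-(3,4-dimethoxyphenyl)-1-hydroxypropan-2-yl]-4-(1,3-dioxolan-2-yl)-6-methoxyphenol | COc1ccc([C@H]([C@@H](C)c2cc(C3OCCO3)cc(OC)c2O)O)cc1OC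
F6 | step 6 | formate ester of 7 | COc1ccc([C@H]([C@@H](C)c2cc(CO[Si](C)(C)C(C)(C)C)co2)OC=O)cc1OC
F7 | step 6 | 2,2-dichlorovinyl ether of 7 | COc1ccc([C@H]([C@@H](C)c2cc(CO[Si](C)(C)C(C)(C)C)co2)OC=C(Cl)Cl)cc1OC
F8 | step 5 | 2-bromo-1-(3,4-dimethoxyphenyl)propan-1-one | CC(Br)C(=O)c1ccc(OC)c(OC)c1
F9 | step 5 | [4-(tert-butyldimethylsilyloxymethyl)furan-2-yl]lithium | [Li]c1cc(CO[Si](C)(C)C(C)(C)C)co1
F10 | step 5 | [4-(tert-butyldimethylsilyloxymethyl)furan-2-yl]zinc iodide | I[Zn]c1cc(CO[Si](C)(C)C(C)(C)C)co1
F11 | step 5 | (2S)-2-[4-(tert-butyldimethylsilyloxymethyl)furan-2-yl]-1-(3,4-dimethoxyphenyl)propan-1-one | COc1ccc(C(=O)[C@@H](C)c2cc(CO[Si](C)(C)C(C)(C)C)co2)cc1OC
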